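The flavone is cut at O1–C2 and C2–C3 to an o-hydroxyaryl methoxymethyl ketone, whose ring A is then unfolded into an open tetraketide. In ring A the oxygens on C5, C7 and C8a sit on former carbonyl carbons, while C6 and C8 are former α-carbons that already carry methoxy groups, as expected for a polyketide with methoxyacetate extender units. The key step folds methyl 2,4,8-trimethoxy-3,5,7-trioxooctanoate by intramolecular Claisen condensation: the only methylene flanked by two ketones (chain C6) attacks the ester carbon (chain C1), forging C4a–C5, closing and aromatising ring A, and leaving C4 and the methoxylated C3 as a methoxyacetyl side chain.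

Key step: step 4

Remark: ring atoms are given in flavone numbering and chain atoms as chain C1–C8 counted from the ester carbon; 2, 4, 6 and 11 are drawn as keto forms although they should be largely enolised, their C–H stereocentres are labile and the target is achiral, so no configuration is assigned.

Step 1
Reactants: 1 methyl 2-methoxyacetate (two molecules)
Product: 2 methyl 2,4-dimethoxy-3-oxobutanoate
Conditions: NaH (0.55 equiv), MeOH (cat.), THF, 0 → 50 °C; then 1 M HCl, 0 °C
Reagents that add atoms: none
Why: Self-Claisen condensation of an α-alkoxy ester, in which the ester enolate of 1 acylates a second molecule and the equilibrium is pulled over by deprotonation of the doubly activated C2–H of 2 and by loss of hydrogen.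

Step 2
Reactants: 2 methyl 2,4-dimethoxy-3-oxobutanoate; 3 N-methoxy-N-methylacetamide
Product: 4 methyl 2,4-dimethoxy-3,5-dioxohexanoate
Conditions: LiN(iPr)2 (2.2 equiv), THF, −78 → 0 °C; then 3 (1.0 equiv), −78 → 0 °C; cold dilute HCl to pH 3
Reagents that add atoms: none
Why: γ-Acylation of a β-keto ester dianion (Weinreb ketone synthesis): after the acidic C2–H the second equivalent of base removes a C4 proton, and this more reactive γ-carbanion should be acetylated by the N-methoxy-N-methylamide, which releases the new ketone only on acidic quench so that the product cannot protonate unreacted dianion.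

Step 3
Reactants: 4 methyl 2,4-dimethoxy-3,5-dioxohexanoate; 5 N,2-dimethoxy-N-methylacetamide
Product: 6 methyl 2,4,8-trimethoxy-3,5,7-trioxooctanoate
Conditions: LiN(iPr)2 (3.3 equiv), THF, −78 → 0 °C; then 5 (1.0 equiv), −78 → 0 °C; cold dilute HCl to pH 3, rapid extraction, crude 6 used at once
Reagents that add atoms: none
Why: Terminal acylation of a 3,5-diketo ester trianion (polyanion Claisen-type acylation, Weinreb ketone synthesis): once C2–H and C4–H are removed the third equivalent of base can only deprotonate the methyl group, and this least delocalised carbanion should be methoxyacetylated; the chain is built stepwise because coupling a dianion with an enolisable β-keto ester salt would invite proton exchange and scrambling of the partners.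

Step 4
Reactants: 6 methyl 2,4,8-trimethoxy-3,5,7-trioxooctanoate
Product: 7 1-(2,4,6-trihydroxy-3,5-dimethoxyphenyl)-2-methoxyethan-1-one
Conditions: NaOMe (6 equiv), degassed MeOH, Ar, 0 → 50 °C; then cold 2 M HCl to pH 2
Reagents that add atoms: none
Why: Methoxide turns the chain into its polyenolate, the chain C6 carbanion adds to the chain C1 ester carbonyl, methoxide is expelled, and the cyclohexane-1,3,5-trione so formed tautomerises to the phloroglucinol, whose phenoxide is the thermodynamic sink. The closest known reaction is the base-induced Claisen (Dieckmann-type) cyclisation of 3,5,7-triketo esters to acylphloroglucinols, applied here to a chain that carries methoxy groups at chain C2, C4 and C8. Ring A closes in a 6-exo-trig mode, the ester C=O lying outside the forming six-membered ring, and no stereocentre is created because the labile centres at chain C2 and C4 vanish on aromatisation. The step needs Claisen folding to beat the chain C2-to-C7 aldol folding and the O-acylation that gives a 4-hydroxy-2-pyranone: excess methoxide keeps the three ketones masked as enolates so that the ester is the best electrophile left, the aldol adduct has a quaternary chain C2 (OMe, CO2Me) that cannot aromatise without losing its ester and should therefore revert, and the pyranone is reopened by methoxide to the same chain. A second aromatisable path, aldol attack of chain C8 on the chain C3 ketone, is disfavoured because C8–H is the least acidic C–H of the chain and C3 lies between two enolised positions. The product has a mirror plane through the acyl-bearing carbon and the para carbon, so its two ortho hydroxyls are equivalent and either may become O1.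

Step 5
Reactants: 7 1-(2,4,6-trihydroxy-3,5-dimethoxyphenyl)-2-methoxyethan-1-one
Product: 8 1-(2-hydroxy-3,4,5,6-tetramethoxyphenyl)-2-methoxyethan-1-one
Conditions: Me2SO4 (2.05 equiv), K2CO3 (2.5 equiv), acetone, reflux
Reagents that add atoms: dimethyl sulfate, COS(=O)(=O)OC
Why: Williamson O-methylation under weak-base control: the para hydroxyl and one of the two equivalent ortho hydroxyls should be methylated, while the remaining ortho hydroxyl is held in a six-membered hydrogen bond to the ketone and resists K2CO3/Me2SO4 at this stoichiometry, and the fully substituted ring leaves no site for C-methylation.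

Step 6
Reactants: 8 1-(2-hydroxy-3,4,5,6-tetramethoxyphenyl)-2-methoxyethan-1-one; 9 2,4-dimethoxybenzoyl chloride
Product: 11 1-(2,4-dimethoxyphenyl)-3-(2-hydroxy-3,4,5,6-tetramethoxyphenyl)-2-methoxypropane-1,3-dione, via O-aroyl ester 10 (not isolated)
Conditions: 9 (1.2 equiv), DMAP (cat.), pyridine, 0 → 60 °C; then powdered KOH (4 equiv), 50 °C; aq. AcOH
Reagents that add atoms: none
Why: O-Aroylation of the phenol under nucleophilic catalysis followed in the same pot by a Baker–Venkataraman rearrangement, in which the enolate of the methoxymethyl ketone attacks the neighbouring aryl ester through a six-membered transition state and the aroyl group moves from O to C, driven by formation of the stabilised diketonate and phenoxide.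

Step 7
Reactants: 11 1-(2,4-dimethoxyphenyl)-3-(2-hydroxy-3,4,5,6-tetramethoxyphenyl)-2-methoxypropane-1,3-dione
Product: 12 2-(2,4-dimethoxyphenyl)-3,5,6,7,8-pentamethoxy-4H-chromen-4-one
Conditions: H2SO4 (cat.), AcOH, 80 °C
Reagents that add atoms: none
Why: Acid-catalysed cyclodehydration of an o-hydroxyaryl 1,3-diketone: the phenol adds to the aroyl carbonyl and loss of water from the hemiketal closes O1–C2 and gives the 4-pyranone ring of the 3-methoxyflavone, the aryl and enol methyl ethers being expected to survive brief warming in acetic acid.

Compound list
1 | methyl 2-methoxyacetate | COCC(=O)OC | starting material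
2 | methyl 2,4-dimethoxy-3-oxobutanoate (racemic, enolisable) | COCC(=O)C(OC)C(=O)OC | intermediate
3 | N-methoxy-N-methylacetamide | CC(=O)N(C)OC | starting material
4 | methyl 2,4-dimethoxy-3,5-dioxohexanoate (epimerisable mixture, largely enolised) | CC(=O)C(OC)C(=O)C(OC)C(=O)OC | intermediate
5 | N,2-dimethoxy-N-methylacetamide | COCC(=O)N(C)OC | starting material
6 | methyl 2,4,8-trimethoxy-3,5,7-trioxooctanoate (epimerisable mixture, largely enolised) | COCC(=O)CC(=O)C(OC)C(=O)C(OC)C(=O)OC | intermediate
7 | 1-(2,4,6-trihydroxy-3,5-dimethoxyphenyl)-2-methoxyethan-1-one | COCC(=O)c1c(O)c(OC)c(O)c(OC)c1O | intermediate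
8 | 1-(2-hydroxy-3,4,5,6-tetramethoxyphenyl)-2-methoxyethan-1-one | COCC(=O)c1c(O)c(OC)c(OC)c(OC)c1OC | intermediate
9 | 2,4-dimethoxybenzoyl chloride | COc1ccc(C(=O)Cl)c(OC)c1 | starting material
10 | 2,3,4,5-tetramethoxy-6-(2-methoxyacetyl)phenyl 2,4-dimethoxybenzoate | COCC(=O)c1c(OC(=O)c2ccc(OC)cc2OC)c(OC)c(OC)c(OC)c1OC | intermediate
11 | 1-(2,4-dimethoxyphenyl)-3-(2-hydroxy-3,4,5,6-tetramethoxyphenyl)-2-methoxypropane-1,3-dione (racemic, enolisable) | COc1ccc(C(=O)C(OC)C(=O)c2c(O)c(OC)c(OC)c(OC)c2OC)c(OC)c1 | intermediate
12 | 2-(2,4-dimethoxyphenyl)-3,5,6,7,8-pentamethoxy-4H-chromen-4-one | COc1ccc(-c2oc3c(OC)c(OC)c(OC)c(OC)c3c(=O)c2OC)c(OC)c1 | target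

Total step count: 7 steps.
Longest linear sequence: 7 steps (1 → 2 → 4 → 6 → 7 → 8 → 11 → 12); 3, 5 and 9 enter as purchased building blocks.

Steps most likely to fail

Step 4. The chain may fold in the aldol sense (chain C2 onto C7 followed by loss of the ester group, or chain C8 onto C3). It may also lactonise to the pyranone faster than it C-acylates, be cut by retro-Claisen attack of methoxide, or give a product that is oxidised in the basic medium. The fallback gives up the open-chain approach to ring A for an aromatic one that sets out from 5 and returns at 8. Commercial pentamethoxybenzene (COc1cc(OC)c(OC)c(OC)c1OC) would be lithiated at its only ring C–H with n-BuLi in THF at 0 °C, a directed ortho metalation between two methoxy groups. Acylation with 5 would give 2-methoxy-1-(2,3,4,5,6-pentamethoxyphenyl)ethan-1-one F1. One equivalent of BCl3 in CH2Cl2 at −78 → 0 °C should then remove one of the two equivalent methyl groups ortho to the carbonyl through a six-membered boron chelate. This would give 8 and make steps 1 to 5 unnecessary.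

Step 3. Formation of the trianion may be incomplete, the carbanion may deprotonate the amide instead of adding to it, and the labile tetracarbonyl chain may cyclise during acidic work-up. The fallback forms the chain C4–C5 bond instead of C6–C7; it sets out from 2 and returns at 6. The dilithium dianion of 2 (LiN(iPr)2, 2.2 equiv, THF) would be treated with the preformed lithium enolate of commercial methyl 4-methoxyacetoacetate (COCC(=O)CC(=O)OC). Enolate formation masks the ketone and the acidic methylene of that partner, so the γ-carbanion of 2 should attack its ester carbon. This condensation of a 1,3-dicarbonyl dianion with a β-keto ester salt is known chemistry; it bypasses 4 and makes no compound outside the list (F0).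

Step 6. O-Aroylation of the hindered, hydrogen-bonded phenol may stall, and hydroxide may cleave the aryl ester faster than the aroyl group migrates. The fallback is an Allan–Robinson flavone synthesis that sets out from 8 and 9 and returns at 12. Compound 9 and sodium 2,4-dimethoxybenzoate would give 2,4-dimethoxybenzoic anhydride F2. Heating 8 with F2 and sodium 2,4-dimethoxybenzoate at about 180 °C, followed by brief treatment with aqueous ethanolic KOH to destroy excess anhydride, should aroylate, rearrange and cyclise in one operation. This would deliver 12 directly and replace steps 6 and 7.

Further compounds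
F1 | step 4 | 2-methoxy-1-(2,3,4,5,6-pentamethoxyphenyl)ethan-1-one | COCC(=O)c1c(OC)c(OC)c(OC)c(OC)c1OC
F0 | step 3 | none | none
F2 | step 6 | 2,4-dimethoxybenzoic anhydride | COc1ccc(C(=O)OC(=O)c2ccc(OC)cc2OC)c(OC)c1
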